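## The problem

Target 37 is a trans-fused hydroazulene, numbered here C1 (methyl-bearing ring-fusion carbon), C2, C3, C4 (tertiary carbon with the isopropyl group and the 4-hydroxybenzoate), C5 (ring-fusion CH), C6 (CHOH), C7=C8(CH3), C9 (ketone) and C10 (CH2); α is the face of the C1 methyl, β the face of H-5. Its cyclopentane (C1–C5) and cycloheptenone (C1, C5–C10) share the C1–C5 bond, and four contiguous stereocentres, C1 (R), C4 (R), C5 (S) and C6 (S), must be set: the C1 methyl and the C4 oxygen are α, H-5 and the isopropyl group are β, and the C6 hydroxyl is anti to the C4 oxygen. C1 is an all-carbon quaternary centre that nothing else in the molecule can induce, so it must come from an enantioselective step and then steer the others in a relay: C1 the face of attack at C4, O4 the faces at C5 and C6. The sensitive groups are the hindered tertiary aryl ester (which can migrate to the 1,3-related C6 hydroxyl under base), the γ-hydroxy enone with its vinylogously acidic H-6, the free phenol, and, in any precursor with a C6 ketone, a tertiary aldol unit open to retro-aldol cleavage, dehydration and C5 epimerisation. Acylating a tertiary alcohol wedged between an isopropyl group and a ring fusion is a problem in its own right. The feature that opens the molecule is the C1–C5 bond: it links a quaternary carbon to a CH lying between the C4 carbinol and the C6 oxygen, the pattern left when, in a fused cyclohexane-1,2-diol monosulfonate, the quaternary carbon shifts from the carbinol carbon (C6) to the sulfonate carbon (C5). Undoing that shift turns both odd-membered rings into a cis-decalin (ring A: C1–C6; ring B: C1, C6–C10) of the kind a Robinson annulation delivers.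

## Retrosynthesis

**37 ⇐ 36 ⇐ 35 ⇐ 34 (O–Si bonds, C7=C8 π bond, C9 ketal).** The γ-hydroxy enone and the phenol are unveiled last because they are the least robust parts. The C8 methyl is already present, so dehydrogenation of ketone 35 can only run toward C7 (C10 adjoins quaternary C1). Introducing the methyl later would cost extra steps on an enone. The forward steps must be non-basic, so that the ester stays on O4.

**34 ⇐ 27 + 32 (acyl C–O4 bond).** The ester is placed after C6 has been reduced and silylated. Acylating β-hydroxy ketone 23 would give a β-acyloxy ketone primed for elimination, and acylating after enone formation would expose the enone to an alkoxide. Acid chloride 32 comes in two steps from 4-hydroxybenzoic acid 28 via 30. The forward reaction must acylate a hindered tertiary alkoxide without moving the O6 silyl group.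

**27 ⇐ 25 ⇐ 23 (C6–H bond, O6–Si bond).** The C6 carbinol is taken back to the ketone that the rearrangement produces. The neighbouring C4 hydroxyl is the only handle for the C6 configuration, so the reduction has to be delivered from O4. An external hydride would enter from the open β face and give the wrong epimer.

**23 ⇐ 21 (C1–C5 cut, C1–C6 re-formed).** This is the key disconnection. Cutting C1–C5 rather than a peripheral bond of the seven-membered ring (C8–C9 or C1–C10) converts both rings at once into a cis-decalin and replaces a medium-ring closure by a stereospecific 1,2-shift. The precursor, all-cis triol monomesylate 21, has only six-membered rings. The forward reaction must make C1, not C3, migrate and must deliver the aldol product without cleaving it.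

**21 ⇐ 19 ⇐ 16 (S–O5 bond; C5–O and C6–O bonds).** The mesylate goes on the only secondary hydroxyl. The two new C–O bonds come from a syn-dihydroxylation of the C5=C6 alkene, which must occur on the α face, syn to the C4 hydroxyl and to the angular methyl. This is against the steric bias and is asked of a hydroxyl-directed osmylation. An epoxide route would give the trans arrangement, which cannot rearrange in this way.

**16 ⇐ 14 + 15 (C4–C11 bond).** The isopropyl group is added to the enone carbonyl of 14. This is simpler than carrying it through the annulation, and it creates the tertiary allylic alcohol that directs the next step. The nucleophile must add 1,2 and anti to the C1 methyl.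

**14 ⇐ 12 ⇐ 7 + 9, with auxiliary 8 (C5=C6 and C1–C2 bonds).** Robinson annulation assembles twelve of the fifteen skeletal carbons from two components. The Michael step is run through the chiral imine of 7 because that both directs alkylation to the methyl-bearing α-carbon and sets C1. C8 is an uncontrolled bystander, tolerated because it becomes sp2 in 36.

**7 ⇐ 5 ⇐ 3 ⇐ 1 + 2.** Monoketal 7 comes from the symmetrical 2,5-dimethylcyclohexane-1,4-dione 5, which is made by the classical methylation–decarboxylation of dimethyl succinylsuccinate 1. This is preferred over saturating 2,5-dimethylbenzoquinone, which stops at the hydroquinone under mild hydrogenation.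

## Roads not taken

**Alternative 1:** The cut removes C1–C10 and C7–C8 in a formal [4+3] annulation. Forward, Rh2(S-PTAD)4 A4 (dirhodium tetrakis[(S)-N-phthaloyl-1-adamantylglycinate], divalent rhodium) would decompose siloxyvinyl diazoacetate A3, the carbenoid would cyclopropanate the vinyl group of diene A2, and Cope rearrangement on warming would give cycloheptadiene A1.
- Merits: catalytic enantiocontrol, the seven-membered ring and quaternary C1 in one operation, C9 already oxygenated, and a C5=C6 alkene that could later take H-5 and O-6 in one syn addition.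
- Weak points: the Cope step must form a quaternary centre at a fully substituted diene terminus; C8 arrives as an ester that has to be reduced to a methyl group over several redox steps; the isopropyl carbinol still has to be added to a cyclopentanone next to the ring fusion.
- Comparison: this road reaches the bicycle in fewer steps and with a catalytic rather than auxiliary-based asymmetric step, and in that respect it is better. The chosen plan sets against it that every carbon arrives at its final oxidation level and that C4, C5 and C6 are relayed from C1 by substrate control and mechanism, with stoichiometric OsO4 as the price.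

**Alternative 2:** The cut removes the C1–CH3 bond and C5–C6. Forward, CuTC A9 (copper thiophene-2-carboxylate, monovalent copper) with a chiral phosphoramidite would catalyse addition of Me3Al A7 to cyclopentenone A6, and the aluminium enolate would be trapped through C5 by 2,2-dimethoxyacetaldehyde A8 to give aldol A5.
- Merits: C1, C5 and C6 and two bonds in one flask, from cheap materials.
- Weak points: copper-catalysed formation of quaternary centres is less selective on cyclopentenones than on cyclohexenones; the C6 configuration rests on an aldol with no firm model; the seven-membered ring must still be closed by aldol condensation of C8 onto C7, where enolisation toward C10 would close a five-membered ring instead; the isopropyl addition meets a retro-aldol-prone β-hydroxy cyclopentanone.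
- Comparison: on paper this is the shortest road. The chosen plan sets against it a ring construction with no competing ring size and a C5 configuration fixed by mechanism.

**Alternative 3:** The cut removes C8–C9. Forward, Bu3SnH A12 and AIBN A13 would convert phenyl selenoester A11 into the C9 acyl radical, which would add in a 7-endo mode to C8 of the propenyl ketone and give dione A10.
- Merits: a polarity-matched closure that delivers the seven-membered ring with both carbonyls in place and does not touch existing stereocentres.
- Weak points: the whole stereotriad C1/C4/C5 must already exist in A11, so the hard problem is only moved; the C6 and C9 carbonyls of A10 must then be told apart and C6 reduced stereoselectively with O4 silylated and unable to direct; a stoichiometric tin reagent is needed.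
- Comparison: the ring closure itself is more direct than the chosen sequence of annulation and shift. The chosen plan sets against it that C6 and C9 are differentiated from the start (ketone versus dioxolane) and that the stereotriad is built together with the ring system.

Key step: step 9

Remarks on the chemistry (assumptions):
- Locants and α/β are those defined in the first section; CIP descriptors refer to these locants.
- C8 is carried as a pair of epimers from 7 to 35 and is left undefined in the SMILES, because it becomes sp2 in 36.
- (R)-1-Phenylethylamine is chosen because the established sense of induction ((S)-amine giving (R)-2-methyl-2-(3-oxobutyl)cyclohexanone) corresponds here to the antipodal arrangement at C1.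

## Route

Step 1
Reactants: 1 dimethyl 2,5-dioxocyclohexane-1,4-dicarboxylate; 2 iodomethane
Product: 3 dimethyl 1,4-dimethyl-2,5-dioxocyclohexane-1,4-dicarboxylate
Conditions: MeI (2.5 equiv), K2CO3, acetone, reflux
Reagents that add atoms: iodomethane, CI
Why: Double C-alkylation of the two β-keto ester enolates; the new quaternary centres are of no stereochemical consequence because both lose their ester group in step 2.

Step 2
Reactants: 3 dimethyl 1,4-dimethyl-2,5-dioxocyclohexane-1,4-dicarboxylate
Product: 5 2,5-dimethylcyclohexane-1,4-dione, via keto diacid 4 (not isolated)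
Conditions: H2SO4 (10% aq), reflux
Reagents that add atoms: none
Why: Acid-catalysed ester hydrolysis and decarboxylation of the β-keto acids; acid is used because non-enolisable β-keto esters ring-open by retro-Claisen cleavage in base. The α-centres equilibrate, so 5 is a cis/trans mixture.

Step 3
Reactants: 5 2,5-dimethylcyclohexane-1,4-dione; 6 ethylene glycol
Product: 7 6,9-dimethyl-1,4-dioxaspiro[4.5]decan-8-one (route locants: C6 ketone, C9 dioxolane)
Conditions: ethylene glycol (1.0 equiv), TsOH (cat.), toluene, Dean–Stark reflux; bis-ketal and dione recycled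
Reagents that add atoms: ethylene glycol, OCCO
Why: Acid-catalysed ketalisation; the two carbonyls are symmetry-equivalent, so mono-protection is statistical but gives one constitution only. C8 is now fixed (racemic) while C1 stays epimerisable.

Step 4
Reactants: 7 6,9-dimethyl-1,4-dioxaspiro[4.5]decan-8-one; 8 (R)-1-phenylethylamine; 9 methyl vinyl ketone
Product: 12 (1R)-diketone (6,9-dimethyl-9-(3-oxobutyl)-1,4-dioxaspiro[4.5]decan-8-one), via imine 10 (not isolated), via Michael adduct imine 11 (not isolated)
Conditions: 8, toluene, Dean–Stark reflux; then MVK, THF, 25–40 °C; then AcOH/NaOAc, H2O, 25 °C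
Reagents that add atoms: methyl vinyl ketone, CC(=O)C=C; water, O
Why: Asymmetric Michael addition of a chiral imine through its more substituted secondary enamine tautomer (aza-ene-type transfer). Bond formation occurs only at the methyl-bearing α-carbon and on the enamine face anti to the phenyl group of the auxiliary, so C1 should be set as R whatever its initial configuration.

Step 5
Reactants: 12 (1R)-diketone
Product: 14 (1R)-enone (1,8-dimethyl-9,9-ethylenedioxy-decal-5-en-4-one), via ketol 13 (not isolated)
Conditions: NaOMe, MeOH, 60 °C
Reagents that add atoms: none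
Why: Intramolecular aldol condensation completing the Robinson annulation; the methyl-ketone enolate closes ring A onto C6 and the ketol dehydrates to the conjugated enone. The dioxolane is inert to methoxide.

Step 6
Reactants: 14 (1R)-enone; 15 isopropylmagnesium chloride
Product: 16 (1R,4R)-tertiary allylic alcohol (4α-hydroxy-4β-isopropyl)
Conditions: CeCl3 (anhydrous), i-PrMgCl, THF, −78 to 0 °C; aq NH4Cl
Reagents that add atoms: isopropylmagnesium chloride, CC(C)[Mg]Cl
Why: 1,2-Addition of an organocerium reagent to an enone, which suppresses enolisation, β-hydride reduction and conjugate addition. The nucleophile should enter quasi-axially on the β face, anti to the angular C1 methyl, leaving the hydroxyl α (4R).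

Step 7
Reactants: 16 (1R,4R)-tertiary allylic alcohol; 17 osmium tetroxide
Product: 19 (1R,4R,5S,6R)-all-cis decalin-4,5,6-triol, via osmate ester 18 (not isolated)
Conditions: OsO4 (1.05 equiv), TMEDA, CH2Cl2, −78 °C; then aq Na2SO3, THF, 60 °C
Reagents that add atoms: osmium tetroxide, O=[Os](=O)(=O)=O
Why: Hydroxyl-directed syn-dihydroxylation with the OsO4–TMEDA complex: hydrogen bonding of the allylic hydroxyl to the diamine-ligated oxidant should deliver osmium to the α face of C5=C6, syn to O4 and against the bias of the angular methyl. This sets C5 (S) and C6 (R) and makes the ring fusion cis; sulfite cleaves the hexavalent osmium glycolate reductively.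

Step 8
Reactants: 19 (1R,4R,5S,6R)-triol; 20 methanesulfonyl chloride
Product: 21 (1R,4R,5S,6R)-triol 5-O-methanesulfonate
Conditions: MsCl (1.2 equiv), Et3N, CH2Cl2, −20 to 0 °C
Reagents that add atoms: methanesulfonyl chloride, CS(=O)(=O)Cl
Why: Sulfonylation through sulfene; only the secondary C5 hydroxyl should react, since both neighbours are hindered tertiary alcohols. The all-cis arrangement rules out epoxide closure.

Step 9
Reactants: 21 (1R,4R,5S,6R)-triol 5-O-methanesulfonate
Product: 23 (1R,4R,5R)-trans-fused 4-hydroxy-hydroazulen-6-one with C9 dioxolane, via chloroaluminium dialkoxide 22 (not isolated)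
Conditions: Et2AlCl (3 equiv), CH2Cl2, −78 to −20 °C; then aq KNaC4H4O6 (potassium sodium tartrate), 0 °C
Reagents that add atoms: none
Why: Semipinacol (pinacol-type) rearrangement of a vicinal diol monosulfonate, the reaction type by which cis-fused decalindiol monosulfonates are turned into hydroazulenones and steroidal diol monosulfonates into ring-contracted, ring-expanded ketones. Et2AlCl first ties the syn-diaxial C4 and C6 hydroxyls into cyclic dialkoxide 22, which holds ring A in the chair with the C5 mesylate and the isopropyl group equatorial, and further Et2AlCl ionises the mesylate. Loss of mesylate is concerted with migration of the antiperiplanar C6–C1 bond and formation of the C6 carbonyl, so C1–C5 is made as C1–C6 breaks. Neither ring is closed by a cyclisation in the usual sense: the cyclopentane arises by excision of C6 from ring A and the cycloheptanone by insertion of C5 into ring B, both in the same suprafacial 1,2-shift. The one new stereocentre, C5, is fixed by the mechanism: C1 enters anti to the departing oxygen with inversion at C5 and retention at C1, which places H-5 trans to the C1 methyl (5R here because C6 now outranks C4). The step needs C1 rather than C3 to migrate, since the C4 oxygen can also push and C4–C3 is equally antiperiplanar; this should be secured by the much higher migratory aptitude of a tertiary over a primary alkyl group and by relief of strain between the fully substituted C1 and C6. Epoxide closure and elimination are excluded because all three oxygens are cis and C4 and C6 carry no hydrogen. The product is formed as a chelated aluminium aldolate and quenched cold, which guards the β-hydroxy ketone against retro-aldol cleavage and C5 epimerisation.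

Step 10
Reactants: 23 (1R,4R,5R)-4-hydroxy-hydroazulen-6-one
Product: 25 (1R,4R,5S,6S)-4,6-diol, via alkoxyborohydride 24 (not isolated)
Conditions: Me4NBH(OAc)3 (5 equiv), MeCN/AcOH, −35 to −20 °C
Reagents that add atoms: none
Why: Evans–Saksena reduction of a β-hydroxy ketone: ligand exchange places the borohydride on O4 and hydride should be delivered internally to the α face of C6, giving the 6β-alcohol anti to O4. The reagent does not reduce ketones without such delivery, and the cold acidic medium avoids retro-aldol cleavage.

Step 11
Reactants: 25 (1R,4R,5S,6S)-4,6-diol; 26 tert-butyldimethylsilyl triflate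
Product: 27 6-O-TBS ether of 25
Conditions: TBSOTf (1.1 equiv), 2,6-lutidine, CH2Cl2, −78 °C
Reagents that add atoms: tert-butyldimethylsilyl triflate, CC(C)(C)[Si](C)(C)OS(=O)(=O)C(F)(F)F
Why: Silylation of the secondary alcohol with a silyl triflate; the tertiary C4 hydroxyl should not compete at −78 °C with one equivalent. The TBS ether masks O6 during acylation and oxidation.

Step 12
Reactants: 28 4-hydroxybenzoic acid; 29 tert-butyldimethylsilyl chloride
Product: 30 tert-butyldimethylsilyl 4-(tert-butyldimethylsilyloxy)benzoate
Conditions: TBSCl (2.3 equiv), imidazole, DMF, 25 °C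
Reagents that add atoms: tert-butyldimethylsilyl chloride, CC(C)(C)[Si](C)(C)Cl
Why: Standard silylation of both the phenol and the carboxylic acid.

Step 13
Reactants: 30 tert-butyldimethylsilyl 4-(tert-butyldimethylsilyloxy)benzoate; 31 oxalyl chloride
Product: 32 4-(tert-butyldimethylsilyloxy)benzoyl chloride
Conditions: (COCl)2, DMF (cat.), CH2Cl2, 0 to 25 °C
Reagents that add atoms: oxalyl chloride, ClC(=O)C(=O)Cl
Why: Direct conversion of a silyl ester into the acid chloride by Vilsmeier-type activation under neutral conditions that leave the aryl silyl ether intact.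

Step 14
Reactants: 27 6-O-TBS ether; 32 4-(tert-butyldimethylsilyloxy)benzoyl chloride
Product: 34 4-O-[4-(tert-butyldimethylsilyloxy)benzoyl] 6-O-TBS hydroazulene with C9 dioxolane, via lithium alkoxide 33 (not isolated)
Conditions: n-BuLi (1.05 equiv), THF, −78 °C; then 32, −78 to 0 °C
Reagents that add atoms: 4-(tert-butyldimethylsilyloxy)benzoyl chloride, CC(C)(C)[Si](C)(C)Oc1ccc(C(=O)Cl)cc1
Why: Acylation of a lithium tertiary alkoxide with an acid chloride, the usual answer to a tertiary alcohol too hindered for amine-catalysed esterification. Low temperature and the lithium counter-ion disfavour 1,5-migration of the O6 silyl group.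

Step 15
Reactants: 34 diprotected ester with C9 dioxolane
Product: 35 C9 ketone (4-O-aroyl, 6-O-TBS)
Conditions: PPTS, acetone/H2O, 55 °C
Reagents that add atoms: water, O
Why: Mild acid-catalysed ketal hydrolysis that should spare both silyl ethers and the tertiary benzoate. C8 becomes epimerisable, but both epimers converge in step 16.

Step 16
Reactants: 35 C9 ketone
Product: 36 C7=C8 enone (bis-TBS ether of the target)
Conditions: IBX (2-iodoxybenzoic acid, 2.5 equiv), DMSO/fluorobenzene, 65 °C
Reagents that add atoms: none
Why: IBX dehydrogenation of a ketone through its enol. Only the C8 side can be desaturated because C10 adjoins quaternary C1, so the enone forms regiospecifically and the C8 stereocentre disappears.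

Step 17
Reactants: 36 bis-TBS enone
Product: 37 target, (1R,4R,5S,6S)-6-hydroxy-4-isopropyl-1,8-dimethyl-9-oxo-hydroazul-7-en-4-yl 4-hydroxybenzoate
Conditions: HF·pyridine, pyridine, THF, 0 to 25 °C
Reagents that add atoms: none
Why: Fluoride cleavage of the aryl and the secondary alkyl silyl ether in one operation. The buffered, non-basic medium avoids 1,3-acyl migration from O4 to O6 and vinylogous enolisation at C6.

## Compound list

1 | dimethyl 2,5-dioxocyclohexane-1,4-dicarboxylate (dimethyl succinylsuccinate) | COC(=O)C1CC(=O)C(C(=O)OC)CC1=O | starting material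
2 | iodomethane | CI | starting material
3 | dimethyl 1,4-dimethyl-2,5-dioxocyclohexane-1,4-dicarboxylate (cis/trans mixture) | COC(=O)C1(C)CC(=O)C(C)(C(=O)OC)CC1=O | intermediate
4 | 1,4-dimethyl-2,5-dioxocyclohexane-1,4-dicarboxylic acid | CC1(C(=O)O)CC(=O)C(C)(C(=O)O)CC1=O | intermediate (not isolated)
5 | 2,5-dimethylcyclohexane-1,4-dione (cis/trans mixture) | CC1CC(=O)C(C)CC1=O | intermediate
6 | ethylene glycol | OCCO | starting material
7 | 6,9-dimethyl-1,4-dioxaspiro[4.5]decan-8-one (racemic, cis/trans mixture) | CC1CC2(OCCO2)C(C)CC1=O | intermediate
8 | (R)-1-phenylethylamine | C[C@@H](N)c1ccccc1 | starting material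
9 | methyl vinyl ketone | CC(=O)C=C | starting material
10 | N-[(1R)-1-phenylethyl] ketimine of 7 | CC1CC2(OCCO2)C(C)CC1=N[C@H](C)c1ccccc1 | intermediate (not isolated)
11 | N-[(1R)-1-phenylethyl] C6 ketimine of diketone 12 | CC(=O)CC[C@]1(C)CC2(OCCO2)C(C)CC1=N[C@H](C)c1ccccc1 | intermediate (not isolated)
12 | (9R)-6,9-dimethyl-9-(3-oxobutyl)-1,4-dioxaspiro[4.5]decan-8-one (route C1 = R; both C8 epimers) | CC(=O)CC[C@]1(C)CC2(OCCO2)C(C)CC1=O | intermediate
13 | (1R)-6-hydroxy-1,8-dimethyl-9,9-ethylenedioxy-decalin-4-one (ketol; C6 undefined) | O=C1CC[C@]2(C)CC3(OCCO3)C(C)CC2(O)C1 | intermediate (not isolated)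
14 | (1R)-1,8-dimethyl-9,9-ethylenedioxy-decal-5-en-4-one (both C8 epimers) | O=C1CC[C@]2(C)CC3(OCCO3)C(C)CC2=C1 | intermediate
15 | isopropylmagnesium chloride | CC(C)[Mg]Cl | starting material
16 | (1R,4R)-4-isopropyl-1,8-dimethyl-9,9-ethylenedioxy-decal-5-en-4-ol (4α-OH) | CC(C)[C@]1(O)CC[C@]2(C)CC3(OCCO3)C(C)CC2=C1 | intermediate
17 | osmium tetroxide | O=[Os](=O)(=O)=O | starting material
18 | 5,6-O-osmate ester of triol 19 as its TMEDA chelate (hexavalent osmium) | C[N+]1(C)CC[N+](C)(C)[Os-2]12(=O)(=O)O[C@H]3[C@](O)(C(C)C)CC[C@]4(C)CC5(OCCO5)C(C)C[C@]34O2 | intermediate (not isolated)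
19 | (1R,4R,5S,6R)-4-isopropyl-1,8-dimethyl-9,9-ethylenedioxy-cis-decalin-4,5,6-triol (C1 methyl and all three hydroxyls α) | O[C@H]1[C@](O)(C(C)C)CC[C@]2(C)CC3(OCCO3)C(C)C[C@]12O | intermediate
20 | methanesulfonyl chloride | CS(=O)(=O)Cl | starting material
21 | (1R,4R,5S,6R)-triol 5-O-methanesulfonate | CS(=O)(=O)O[C@H]1[C@](O)(C(C)C)CC[C@]2(C)CC3(OCCO3)C(C)C[C@]12O | intermediate
22 | cyclic chloroaluminium 4,6-dialkoxide of 21 | CS(=O)(=O)O[C@H]1[C@]2(C(C)C)CC[C@]3(C)CC4(OCCO4)C(C)C[C@]13O[Al](Cl)O2 | intermediate (not isolated)
23 | (1R,4R,5R)-4-hydroxy-4-isopropyl-1,8-dimethyl-9,9-ethylenedioxy-trans-hydroazulen-6-one (H-5 β; C1 methyl and O4 α) | CC1CC(=O)[C@@H]2[C@](C)(CC[C@@]2(O)C(C)C)CC13OCCO3 | intermediate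
24 | tetramethylammonium diacetoxy(hydrido)borate of the C4 alkoxide of 23 | CC1CC(=O)[C@@H]2[C@](C)(CC[C@@]2(O[BH-](OC(C)=O)OC(C)=O)C(C)C)CC13OCCO3.C[N+](C)(C)C | intermediate (not isolated)
25 | (1R,4R,5S,6S)-4-isopropyl-1,8-dimethyl-9,9-ethylenedioxy-trans-hydroazulene-4,6-diol (6β-OH) | CC1C[C@H](O)[C@@H]2[C@](C)(CC[C@@]2(O)C(C)C)CC13OCCO3 | intermediate
26 | tert-butyldimethylsilyl triflate | CC(C)(C)[Si](C)(C)OS(=O)(=O)C(F)(F)F | starting material
27 | 6-O-TBS ether of 25 | CC1C[C@H](O[Si](C)(C)C(C)(C)C)[C@@H]2[C@](C)(CC[C@@]2(O)C(C)C)CC13OCCO3 | intermediate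
28 | 4-hydroxybenzoic acid | OC(=O)c1ccc(O)cc1 | starting material
29 | tert-butyldimethylsilyl chloride | CC(C)(C)[Si](C)(C)Cl | starting material
30 | tert-butyldimethylsilyl 4-(tert-butyldimethylsilyloxy)benzoate | CC(C)(C)[Si](C)(C)OC(=O)c1ccc(O[Si](C)(C)C(C)(C)C)cc1 | intermediate
31 | oxalyl chloride | ClC(=O)C(=O)Cl | starting material
32 | 4-(tert-butyldimethylsilyloxy)benzoyl chloride | CC(C)(C)[Si](C)(C)Oc1ccc(C(=O)Cl)cc1 | intermediate
33 | lithium C4 alkoxide of 27 | CC1C[C@H](O[Si](C)(C)C(C)(C)C)[C@@H]2[C@](C)(CC[C@@]2(O[Li])C(C)C)CC13OCCO3 | intermediate (not isolated)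
34 | (1R,4R,5S,6S)-4-O-[4-(TBSO)benzoyl]-6-O-TBS diol with C9 dioxolane | CC1C[C@H](O[Si](C)(C)C(C)(C)C)[C@@H]2[C@](C)(CC[C@@]2(OC(=O)c2ccc(O[Si](C)(C)C(C)(C)C)cc2)C(C)C)CC13OCCO3 | intermediate
35 | (1R,4R,5S,6S)-4-O-[4-(TBSO)benzoyl]-6-O-TBS hydroazulen-9-one | CC1C[C@H](O[Si](C)(C)C(C)(C)C)[C@@H]2[C@](C)(CC[C@@]2(OC(=O)c2ccc(O[Si](C)(C)C(C)(C)C)cc2)C(C)C)CC1=O | intermediate
36 | (1R,4R,5S,6S)-4-O-[4-(TBSO)benzoyl]-6-O-TBS hydroazul-7-en-9-one | CC1=C[C@H](O[Si](C)(C)C(C)(C)C)[C@@H]2[C@](C)(CC[C@@]2(OC(=O)c2ccc(O[Si](C)(C)C(C)(C)C)cc2)C(C)C)CC1=O | intermediate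
37 | (3R,3aS,4S,8aR)-4-hydroxy-6,8a-dimethyl-7-oxo-3-(propan-2-yl)-1,2,3,3a,4,7,8,8a-octahydroazulen-3-yl 4-hydroxybenzoate (route locants: 1R,4R,5S,6S) | CC1=C[C@H](O)[C@@H]2[C@](C)(CC[C@@]2(OC(=O)c2ccc(O)cc2)C(C)C)CC1=O | target

## Step count and least certain steps

Total: 17 steps. Longest linear sequence: 15 steps (steps 1–11 and 14–17); the aryl branch (steps 12 and 13) adds 2.

**Step 9 (key step).**
- What may go wrong: migration of C3 instead of C1 if the C4 alkoxide rather than the C6 alkoxide drives the shift; retro-aldol cleavage, dehydration or C5 epimerisation of the aldol product on the Lewis acid.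
- Fallback: take O4 out of both problems by protecting it while O5 and O6 are still held by osmium. The route is left at osmate ester 18, which is isolated instead of being cleaved. Its only free hydroxyl is silylated (TESOTf, 2,6-lutidine) to the 4-O-triethylsilyl osmate ester F1. Sulfite cleavage gives the 4-O-triethylsilyl 5,6-diol F2 and mesylation the 5-O-mesylate F3. Rearrangement with Et2AlCl, now driven by the O6 aluminium alkoxide alone, gives the β-silyloxy ketone F4, which cannot undergo retro-aldol cleavage. HF·pyridine returns the route at 23.

**Step 7.**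
- What may go wrong: poor facial selectivity, with osmylation from the β face anti to the angular methyl if hydrogen-bond delivery by the hindered tertiary hydroxyl is weak; ionisation of the tertiary allylic alcohol.
- Fallback: Woodward cis-hydroxylation, which places the diol on the face opposite to the one attacked first and so does not rely on the hydroxyl. From 16, I2 and AgOAc in wet AcOH should form the iodonium ion on the open β face and open it with acetate at C6 from the α face, giving the trans iodo acetate F5 in the flask. The neighbouring acetate then displaces iodide at C5 from the α face, and water opens the acetoxonium ion to the cis-hydroxy acetate F6 (drawn as the C5 acetate). Methanolysis (K2CO3, MeOH) returns the route at 19.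

**Step 10.**
- What may go wrong: incomplete ligand exchange at the hindered tertiary hydroxyl, or an internal delivery path crowded by the C1 methyl, leading to no reduction or to poor facial selectivity.
- Fallback: reduction of 23 under thermodynamic control by electron transfer (Li, liquid NH3, THF, −78 °C; NH4Cl). This should give the equatorial 6β-alcohol, because a 6α-oxygen would sit syn-axial to the C1 methyl. The route is rejoined directly at 25 and no new compound is made (entry F0).

**Step 14.**
- What may go wrong: slow acylation of a tertiary alkoxide flanked by the isopropyl group and the silyloxy-bearing C6; 1,5-silyl migration from O6 to O4 followed by acylation at O6.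
- Fallback: form the ester by hydride transfer instead of acyl substitution. From 23, an Evans–Tishchenko reduction with commercial 4-(tert-butyldimethylsilyloxy)benzaldehyde and catalytic SmI2 (THF, −10 °C) should transfer hydride from the O4 hemiacetal to C6 and leave the acyl group on O4, giving the 4-O-aroyl 6β-alcohol F7. Silylation (TBSOTf, 2,6-lutidine) rejoins the route at 34, replacing steps 10, 11 and 14.

**Step 4.**
- What may go wrong: erosion of facial selectivity in the C8 epimer that is mismatched with the auxiliary, which would lower the enantiomeric purity once C8 becomes sp2; partial loss of the dioxolane during imine hydrolysis.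
- Fallback: resolution instead of induction. From 7, base-catalysed Michael addition (KOH cat., MeOH, MVK, 0 °C) gives the racemic diketone F8, and cyclisation as in step 5 gives the racemic enone F9. Preparative chromatography on a chiral stationary phase returns the route at 14.

## Further compounds

F1 | step 9 | 4-O-triethylsilyl osmate ester (TMEDA chelate) | C[N+]1(C)CC[N+](C)(C)[Os-2]12(=O)(=O)O[C@H]3[C@](O[Si](CC)(CC)CC)(C(C)C)CC[C@]4(C)CC5(OCCO5)C(C)C[C@]34O2
F2 | step 9 | 4-O-triethylsilyl 5,6-diol | O[C@H]1[C@](O[Si](CC)(CC)CC)(C(C)C)CC[C@]2(C)CC3(OCCO3)C(C)C[C@]12O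
F3 | step 9 | 4-O-triethylsilyl 5-O-methanesulfonate | CS(=O)(=O)O[C@H]1[C@](O[Si](CC)(CC)CC)(C(C)C)CC[C@]2(C)CC3(OCCO3)C(C)C[C@]12O
F4 | step 9 | 4-O-triethylsilyl hydroazulen-6-one | CC1CC(=O)[C@@H]2[C@](C)(CC[C@@]2(O[Si](CC)(CC)CC)C(C)C)CC13OCCO3
F5 | step 7 | 5β-iodo 6α-acetate of the decalin-4α-ol | I[C@@H]1[C@](O)(C(C)C)CC[C@]2(C)CC3(OCCO3)C(C)C[C@]12OC(C)=O
F6 | step 7 | 5-O-acetyl all-cis triol | CC(=O)O[C@H]1[C@](O)(C(C)C)CC[C@]2(C)CC3(OCCO3)C(C)C[C@]12O
F0 | step 10 | none | none
F7 | step 14 | 4-O-[4-(TBSO)benzoyl] 6β-alcohol with C9 dioxolane | CC1C[C@H](O)[C@@H]2[C@](C)(CC[C@@]2(OC(=O)c2ccc(O[Si](C)(C)C(C)(C)C)cc2)C(C)C)CC13OCCO3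
F8 | step 4 | racemic diketone (12 with its C1 enantiomer) | CC(=O)CCC1(C)CC2(OCCO2)C(C)CC1=O
F9 | step 4 | racemic enone (14 with its C1 enantiomer) | O=C1CCC2(C)CC3(OCCO3)C(C)CC2=C1
A1 | alternative 1 | bicyclic cyclohepta-1,4-diene with C8 ester, C9 silyl enol ether and C4 dioxolane | COC(=O)C1=C(O[Si](C)(C)C(C)(C)C)C[C@@]2(C)CCC3(OCCO3)C2=CC1
A2 | alternative 1 | 6-ethenyl-7-methyl-1,4-dioxaspiro[4.4]non-6-ene | C=CC1=C(C)CCC12OCCO2
A3 | alternative 1 | methyl 3-(tert-butyldimethylsilyloxy)-2-diazobut-3-enoate | COC(=O)C(=[N+]=[N-])C(=C)O[Si](C)(C)C(C)(C)C
A4 | alternative 1 | Rh2(S-PTAD)4, dirhodium tetrakis[(S)-N-phthaloyl-1-adamantylglycinate] | [Rh+2].[Rh+2].[O-]C(=O)[C@@H](N1C(=O)c2ccccc2C1=O)C12CC3CC(CC(C3)C1)C2.[O-]C(=O)[C@@H](N1C(=O)c2ccccc2C1=O)C12CC3CC(CC(C3)C1)C2.[O-]C(=O)[C@@H](N1C(=O)c2ccccc2C1=O)C12CC3CC(CC(C3)C1)C2.[O-]C(=O)[C@@H](N1C(=O)c2ccccc2C1=O)C12CC3CC(CC(C3)C1)C2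
A5 | alternative 2 | 2,3,3-trisubstituted cyclopentanone aldol with C7 dimethyl acetal | O=C1CC[C@](C)(CC(=C)CC)[C@H]1[C@@H](O)C(OC)OC
A6 | alternative 2 | 3-(2-methylidenebutyl)cyclopent-2-en-1-one | O=C1CCC(CC(=C)CC)=C1
A7 | alternative 2 | trimethylaluminium | C[Al](C)C
A8 | alternative 2 | 2,2-dimethoxyacetaldehyde | COC(OC)C=O
A9 | alternative 2 | copper thiophene-2-carboxylate (CuTC) | [Cu+].[O-]C(=O)c1cccs1
A10 | alternative 3 | trans-fused hydroazulene-6,9-dione, 4-O-triethylsilyl (C8 epimers) | CC1CC(=O)[C@@H]2[C@](C)(CC[C@@]2(O[Si](CC)(CC)CC)C(C)C)CC1=O
A11 | alternative 3 | C9 phenyl selenoester with (E)-propenyl ketone at C5 | C/C=C/C(=O)[C@@H]1[C@](C)(CC[C@@]1(O[Si](CC)(CC)CC)C(C)C)CC(=O)[Se]c1ccccc1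
A12 | alternative 3 | tributyltin hydride | CCCC[SnH](CCCC)CCCC
A13 | alternative 3 | azobisisobutyronitrile | CC(C)(C#N)N=NC(C)(C)C#N
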